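**Retrosynthetic overview**

1. Target 20 is traced back to the 5,8-dimethoxy-1,4-naphthoquinone ester 18 (oxidative demethylation, then reduction to the naphthazarin). The ester C–O bond is cut to alcohol 16 and (R)-2-methylbutanoic acid, and quinone 15 comes from naphthol 14 by oxidation.
2. Naphthol 14 is disconnected by a Dötz benzannulation into the aryl(methoxy)carbene complex 5, one of its CO ligands and the terminal alkyne 12; this forms C3–C4, C1–C2 and C1–C8a.
3. The strategy rests on ring B (C1, C2, C3, C4, C4a, C8a) carrying its only carbon substituent at C2, between the C1 carbonyl and an unsubstituted C3–H, on a ring A oxygenated at C5 and C8, which is the pattern an aryl carbene, CO and a 1-alkyne deliver.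
4. Alkyne 12 comes from enal 8 by asymmetric alkynylation (sets the carbinol centre, R) and enal 8 from 2-methylbut-3-en-2-ol by cross-metathesis; carbene 5 comes from 2-bromo-1,4-dimethoxybenzene and Cr(CO)6.
5. Ring order: ring A is bought as the dimethoxybenzene, ring B is closed in step 6; the second stereocentre is bought with the acid.

Key step: step 6

Assumption (remark on the chemistry): the (S,S)-ProPhenol/Zn(CH3)2 catalyst is taken to deliver the alkynyl group to the Si face of E-enals, which gives the (R)-carbinol; should the sense be opposite on enal 8, the (R,R)-ligand is used with nothing else changed.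

**Route**

Step 1
Reactants: 1 2-bromo-1,4-dimethoxybenzene; 2 chromium hexacarbonyl, Cr(CO)6
Product: 5 pentacarbonyl[(2,5-dimethoxyphenyl)(methoxy)methylidene]chromium, via aryllithium 3 (not isolated), via lithium acylchromate 4 (not isolated)
Conditions: n-BuLi, THF, −78 °C; Cr(CO)6, −78 °C to rt; solvent exchange to CH2Cl2, (CH3)3OBF4, 0 °C
Reagents that add atoms: trimethyloxonium tetrafluoroborate, C[O+](C)C.F[B-](F)(F)F
Why: Bromine–lithium exchange gives the aryllithium, which adds to a CO ligand of Cr(CO)6, and O-methylation of the resulting acylchromate with the oxonium salt completes a standard Fischer carbene synthesis of a zerovalent chromium complex.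

Step 2
Reactants: 6 2-methylbut-3-en-2-ol; 7 (E)-but-2-enal
Product: 8 (2E)-4-hydroxy-4-methylpent-2-enal
Conditions: second-generation Hoveyda–Grubbs catalyst RuCl2(H2IMes)(=CH-C6H4-2-OiPr) (3 mol %), 7 (4 equiv), CH2Cl2, 40 °C
Reagents that add atoms: none
Why: Olefin cross-metathesis of the free tertiary allylic alcohol with excess crotonaldehyde loses propene and should give the conjugated E-enal, since neither the hindered carbinol nor the electron-poor enal homodimerises readily.

Step 3
Reactants: 8 (2E)-4-hydroxy-4-methylpent-2-enal; 9 ethynyltrimethylsilane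
Product: 10 (3E,5R)-2-methyl-7-(trimethylsilyl)hept-3-en-6-yne-2,5-diol
Conditions: (S,S)-ProPhenol (20 mol %), Zn(CH3)2 (4 equiv), 9 (3 equiv), toluene, rt then 4 °C; aq NH4Cl
Reagents that add atoms: none
Why: Catalytic asymmetric alkynylation of an α,β-unsaturated aldehyde, in which the dinuclear zinc–ProPhenol complex binds the enal and delivers the alkynylzinc to its Si face to set the (R)-carbinol, while the extra Zn(CH3)2 holds the tertiary hydroxyl as its zinc alkoxide.

Step 4
Reactants: 10 (3E,5R)-2-methyl-7-(trimethylsilyl)hept-3-en-6-yne-2,5-diol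
Product: 11 (3E,5R)-5-[(tert-butyldimethylsilyl)oxy]-2-methyl-7-(trimethylsilyl)hept-3-en-6-yn-2-ol
Conditions: TBSCl (1.1 equiv), imidazole, DMF, 0 °C
Reagents that add atoms: tert-butyldimethylsilyl chloride, CC(C)(C)[Si](C)(C)Cl
Why: Silyl ether formation should be selective for the secondary hydroxyl because the tertiary carbinol is inert to TBSCl and imidazole at 0 °C.

Step 5
Reactants: 11 (3E,5R)-5-[(tert-butyldimethylsilyl)oxy]-2-methyl-7-(trimethylsilyl)hept-3-en-6-yn-2-ol
Product: 12 (3E,5R)-5-[(tert-butyldimethylsilyl)oxy]-2-methylhept-3-en-6-yn-2-ol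
Conditions: K2CO3 (0.3 equiv), CH3OH, 0 °C to rt
Reagents that add atoms: none
Why: Base-catalysed methanolysis of the alkynyl C–Si bond (protiodesilylation) frees the terminal alkyne, and the secondary silyl ether and the stereocentre are stable to this mild base.

Step 6
Reactants: 5 pentacarbonyl[(2,5-dimethoxyphenyl)(methoxy)methylidene]chromium; 12 (3E,5R)-5-[(tert-butyldimethylsilyl)oxy]-2-methylhept-3-en-6-yn-2-ol
Product: 14 2-[(1R,2E)-1-[(tert-butyldimethylsilyl)oxy]-4-hydroxy-4-methylpent-2-en-1-yl]-4,5,8-trimethoxynaphthalen-1-ol, via naphthol chromium tricarbonyl complex 13 (not isolated)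
Conditions: 12 (1.5 equiv), degassed THF (0.05 M), 50 °C, argon; then air, rt; rapid filtration through silica and direct use
Reagents that add atoms: none
Why: Loss of one CO from the zerovalent chromium carbene lets the terminal alkyne insert into the Cr=C bond with its CH carbon bonded to the former carbene carbon (C3–C4), leaving the substituted carbon on chromium. CO insertion there (C1–C2) gives a chromium-bound dienylketene, and ring B closes by 6π electrocyclisation of the ketene carbon onto the only free ortho carbon of the aryl group (C1–C8a), then tautomerises to the naphthol complex 13, which air demetallates. This is the Dötz benzannulation, whose closest precedent is the reaction of aryl(methoxy)carbene chromium complexes with 1-alkynes and propargylic ethers to give 4-methoxy-1-naphthols. No stereocentre is formed, and the propargylic (R)-centre is carried through unchanged under these neutral conditions. The step needs alkyne regiochemistry (secured by H versus the branched silyloxy carbon, and in any case erased once ring B is a quinone on the symmetric 5,8-dioxygenated core), CO insertion in preference to indene formation (favoured by the methoxy carbene in THF at moderate temperature), and a single closure site (the other ortho position carries OCH3). The tertiary hydroxyl should not trap the ketene because lactonisation would place the E alkene in a seven-membered ring, and the skipped enyne cannot cyclopropanate.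

Step 7
Reactants: 14 2-[(1R,2E)-1-[(tert-butyldimethylsilyl)oxy]-4-hydroxy-4-methylpent-2-en-1-yl]-4,5,8-trimethoxynaphthalen-1-ol
Product: 15 2-[(1R,2E)-1-[(tert-butyldimethylsilyl)oxy]-4-hydroxy-4-methylpent-2-en-1-yl]-5,8-dimethoxynaphthalene-1,4-dione
Conditions: (NH4)2Ce(NO3)6 (2.2 equiv), CH3CN/H2O, 0 °C, 10 min
Reagents that add atoms: water, O
Why: Oxidative demethylation of a 4-methoxy-1-naphthol by tetravalent cerium (two one-electron oxidations, water attack at C4, loss of methanol) should give the 1,4-quinone in ring B, which is far more electron-rich than the dimethoxy ring A.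

Step 8
Reactants: 15 2-[(1R,2E)-1-[(tert-butyldimethylsilyl)oxy]-4-hydroxy-4-methylpent-2-en-1-yl]-5,8-dimethoxynaphthalene-1,4-dione
Product: 16 2-[(1R,2E)-1,4-dihydroxy-4-methylpent-2-en-1-yl]-5,8-dimethoxynaphthalene-1,4-dione
Conditions: HF·pyridine, pyridine/THF, 0 °C to rt
Reagents that add atoms: none
Why: Fluoride cleavage of the silyl ether under buffered, weakly acidic conditions avoids the basic media that degrade quinones and should leave the tertiary allylic alcohol intact.

Step 9
Reactants: 16 2-[(1R,2E)-1,4-dihydroxy-4-methylpent-2-en-1-yl]-5,8-dimethoxynaphthalene-1,4-dione; 17 (2R)-2-methylbutanoic acid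
Product: 18 (1R,2E)-1-(5,8-dimethoxy-1,4-dioxo-1,4-dihydronaphthalen-2-yl)-4-hydroxy-4-methylpent-2-en-1-yl (2R)-2-methylbutanoate
Conditions: DCC (1.2 equiv), DMAP (0.1 equiv), CH2Cl2, 0 °C
Reagents that add atoms: none
Why: Steglich esterification through the O-acylisourea and acylpyridinium should acylate only the secondary alcohol, the tertiary one being too hindered, and low temperature with catalytic DMAP should keep the α-centre of the acid from epimerising.

Step 10
Reactants: 18 (1R,2E)-1-(5,8-dimethoxy-1,4-dioxo-1,4-dihydronaphthalen-2-yl)-4-hydroxy-4-methylpent-2-en-1-yl (2R)-2-methylbutanoate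
Product: 20 (1R,2E)-1-(5,8-dihydroxy-1,4-dioxo-1,4-dihydronaphthalen-2-yl)-4-hydroxy-4-methylpent-2-en-1-yl (2R)-2-methylbutanoate, via naphthalenetetrone 19 (not isolated)
Conditions: AgO (4 equiv), 6 M HNO3, 1,4-dioxane, rt, 5 min; then aq Na2S2O4 in the work-up
Reagents that add atoms: water, O
Why: Divalent silver in nitric acid oxidatively demethylates the remaining 1,4-dimethoxy ring to the diquinone (quinone oxygens from water), and dithionite reduces it by two electrons to the naphthazarin, whose two tautomers are one compound.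

**Compound list**

1 | 2-bromo-1,4-dimethoxybenzene | COc1ccc(OC)c(Br)c1 | starting material
2 | chromium hexacarbonyl | [C-]#[O+].[C-]#[O+].[C-]#[O+].[C-]#[O+].[C-]#[O+].[C-]#[O+].[Cr] | starting material
3 | (2,5-dimethoxyphenyl)lithium | [Li]c1cc(OC)ccc1OC | intermediate
4 | lithium pentacarbonyl[(2,5-dimethoxyphenyl)(oxido)methylidene]chromate | [Li+].[O-]C(=[Cr])c1cc(OC)ccc1OC.[C-]#[O+].[C-]#[O+].[C-]#[O+].[C-]#[O+].[C-]#[O+] | intermediate
5 | pentacarbonyl[(2,5-dimethoxyphenyl)(methoxy)methylidene]chromium | COC(=[Cr])c1cc(OC)ccc1OC.[C-]#[O+].[C-]#[O+].[C-]#[O+].[C-]#[O+].[C-]#[O+] | intermediate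
6 | 2-methylbut-3-en-2-ol | C=CC(C)(C)O | starting material
7 | (E)-but-2-enal | C/C=C/C=O | starting material
8 | (2E)-4-hydroxy-4-methylpent-2-enal | CC(C)(O)/C=C/C=O | intermediate
9 | ethynyltrimethylsilane | C#C[Si](C)(C)C | starting material
10 | (3E,5R)-2-methyl-7-(trimethylsilyl)hept-3-en-6-yne-2,5-diol | O[C@H](/C=C/C(C)(C)O)C#C[Si](C)(C)C | intermediate
11 | (3E,5R)-5-[(tert-butyldimethylsilyl)oxy]-2-methyl-7-(trimethylsilyl)hept-3-en-6-yn-2-ol | CC(C)(C)[Si](C)(C)O[C@H](/C=C/C(C)(C)O)C#C[Si](C)(C)C | intermediate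
12 | (3E,5R)-5-[(tert-butyldimethylsilyl)oxy]-2-methylhept-3-en-6-yn-2-ol | CC(C)(C)[Si](C)(C)O[C@H](/C=C/C(C)(C)O)C#C | intermediate
13 | tricarbonylchromium complex of naphthol 14 (chromium on ring B) | CC(C)(C)[Si](C)(C)O[C@H](/C=C/C(C)(C)O)c1cc(OC)c2c(OC)ccc(OC)c2c1O.[Cr].[C-]#[O+].[C-]#[O+].[C-]#[O+] | intermediate
14 | 2-[(1R,2E)-1-[(tert-butyldimethylsilyl)oxy]-4-hydroxy-4-methylpent-2-en-1-yl]-4,5,8-trimethoxynaphthalen-1-ol | CC(C)(C)[Si](C)(C)O[C@H](/C=C/C(C)(C)O)c1cc(OC)c2c(OC)ccc(OC)c2c1O | intermediate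
15 | 2-[(1R,2E)-1-[(tert-butyldimethylsilyl)oxy]-4-hydroxy-4-methylpent-2-en-1-yl]-5,8-dimethoxynaphthalene-1,4-dione | CC(C)(C)[Si](C)(C)O[C@H](/C=C/C(C)(C)O)C1=CC(=O)c2c(OC)ccc(OC)c2C1=O | intermediate
16 | 2-[(1R,2E)-1,4-dihydroxy-4-methylpent-2-en-1-yl]-5,8-dimethoxynaphthalene-1,4-dione | O[C@H](/C=C/C(C)(C)O)C1=CC(=O)c2c(OC)ccc(OC)c2C1=O | intermediate
17 | (2R)-2-methylbutanoic acid | CC[C@@H](C)C(=O)O | starting material
18 | (1R,2E)-1-(5,8-dimethoxy-1,4-dioxo-1,4-dihydronaphthalen-2-yl)-4-hydroxy-4-methylpent-2-en-1-yl (2R)-2-methylbutanoate | CC[C@@H](C)C(=O)O[C@H](/C=C/C(C)(C)O)C1=CC(=O)c2c(OC)ccc(OC)c2C1=O | intermediate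
19 | (1R,2E)-4-hydroxy-4-methyl-1-(1,4,5,8-tetraoxo-1,4,5,8-tetrahydronaphthalen-2-yl)pent-2-en-1-yl (2R)-2-methylbutanoate | CC[C@@H](C)C(=O)O[C@H](/C=C/C(C)(C)O)C1=CC(=O)C2=C(C1=O)C(=O)C=CC2=O | intermediate
20 | (1R,2E)-1-(5,8-dihydroxy-1,4-dioxo-1,4-dihydronaphthalen-2-yl)-4-hydroxy-4-methylpent-2-en-1-yl (2R)-2-methylbutanoate | CC[C@@H](C)C(=O)O[C@H](/C=C/C(C)(C)O)C1=CC(=O)c2c(O)ccc(O)c2C1=O | target

**Step count**

Total: 10 steps. Longest linear sequence: 9 steps (steps 2 to 10); step 1 is the convergent branch.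

**Steps most likely to fail**

Step 6. The vinylcarbene intermediate may close without CO insertion (indene or furan products), or the terminal alkyne may oligomerise on chromium, so that little naphthol forms. The fallback builds ring B from the same alkyne by a thermal, metal-free ring expansion; it sets out from bromide 1 and enyne 12 and comes back at quinone 15.
- Bromide 1 is treated with NaNH2 and 1,1-dimethoxyethene in THF; the 3,6-dimethoxyaryne adds [2+2] to give 2,5,7,7-tetramethoxybicyclo[4.2.0]octa-1,3,5-triene F1.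
- Aqueous HCl hydrolyses the ketal to 2,5-dimethoxybicyclo[4.2.0]octa-1,3,5-trien-7-one F2.
- N-Bromosuccinimide (2 equiv) should give 8,8-dibromo-2,5-dimethoxybicyclo[4.2.0]octa-1,3,5-trien-7-one F3, and aqueous H2SO4 hydrolyses it to 2,5-dimethoxybicyclo[4.2.0]octa-1,3,5-triene-7,8-dione F4.
- Enyne 12 is converted with n-BuLi (2 equiv, THF, −78 °C) into its alkoxide acetylide, which adds to one of the two equivalent carbonyls of F4 to give 8-[(3R,4E)-3-[(tert-butyldimethylsilyl)oxy]-6-hydroxy-6-methylhept-4-en-1-yn-1-yl]-8-hydroxy-2,5-dimethoxybicyclo[4.2.0]octa-1,3,5-trien-7-one F5.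
- Heating F5 in p-xylene should open the four-membered ring to the vinylketene, close it onto the alkyne and shift hydrogen (Moore rearrangement), giving quinone 15 directly with the stereocentre untouched.

Step 10. Ring A is deactivated by the quinone, so forcing the oxidation in nitric acid may ionise the tertiary allylic alcohol or solvolyse or hydrolyse the allylic acyloxy group. The fallback moves the oxidation ahead of the ester; it sets out from silyl ether quinone 15 and comes back at target 20.
- AgO and 6 M HNO3 in dioxane should convert 15 into 2-[(1R,2E)-1-[(tert-butyldimethylsilyl)oxy]-4-hydroxy-4-methylpent-2-en-1-yl]naphthalene-1,4,5,8-tetrone F6.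
- Aqueous Na2S2O4 reduces it to 2-[(1R,2E)-1-[(tert-butyldimethylsilyl)oxy]-4-hydroxy-4-methylpent-2-en-1-yl]-5,8-dihydroxynaphthalene-1,4-dione F7.
- HF·pyridine gives 2-[(1R,2E)-1,4-dihydroxy-4-methylpent-2-en-1-yl]-5,8-dihydroxynaphthalene-1,4-dione F8.
- Steglich esterification with acid 17 (DCC, catalytic DMAP, CH2Cl2, 0 °C) should acylate only the side-chain secondary hydroxyl, since the peri phenols are tied up in hydrogen bonds to the quinone carbonyls, and gives 20.

Step 3. The zinc alkoxide of the free tertiary hydroxyl may disturb the dinuclear catalyst and lower facial selectivity, or the sense of addition may not be the assumed one. The fallback sets the centre by reagent-controlled reduction; it sets out from enal 8 and comes back at diol 10.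
- LiC≡CSi(CH3)3 (2.2 equiv, THF, −78 °C) adds to 8 to give racemic (3E)-2-methyl-7-(trimethylsilyl)hept-3-en-6-yne-2,5-diol F9.
- MnO2 in CH2Cl2 oxidises the allylic and propargylic carbinol to (4E)-6-hydroxy-6-methyl-1-(trimethylsilyl)hept-4-en-1-yn-3-one F10.
- Midland reduction with (R)-Alpine-Borane (B-isopinocampheyl-9-borabicyclo[3.3.1]nonane from (+)-α-pinene) should give (R)-10, because the alkynyl group acts as the small substituent, in the same sense as the reduction of 1-octyn-3-one to (R)-1-octyn-3-ol.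

**Further compounds**

F1 | step 6 | 2,5,7,7-tetramethoxybicyclo[4.2.0]octa-1,3,5-triene | COc1ccc(OC)c2c1CC2(OC)OC
F2 | step 6 | 2,5-dimethoxybicyclo[4.2.0]octa-1,3,5-trien-7-one | COc1ccc(OC)c2c1CC2=O
F3 | step 6 | 8,8-dibromo-2,5-dimethoxybicyclo[4.2.0]octa-1,3,5-trien-7-one | COc1ccc(OC)c2c1C(Br)(Br)C2=O
F4 | step 6 | 2,5-dimethoxybicyclo[4.2.0]octa-1,3,5-triene-7,8-dione | COc1ccc(OC)c2c1C(=O)C2=O
F5 | step 6 | 8-[(3R,4E)-3-[(tert-butyldimethylsilyl)oxy]-6-hydroxy-6-methylhept-4-en-1-yn-1-yl]-8-hydroxy-2,5-dimethoxybicyclo[4.2.0]octa-1,3,5-trien-7-one (both C8 epimers) | CC(C)(C)[Si](C)(C)O[C@H](/C=C/C(C)(C)O)C#CC1(O)C(=O)c2c(OC)ccc(OC)c21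
F6 | step 10 | 2-[(1R,2E)-1-[(tert-butyldimethylsilyl)oxy]-4-hydroxy-4-methylpent-2-en-1-yl]naphthalene-1,4,5,8-tetrone | CC(C)(C)[Si](C)(C)O[C@H](/C=C/C(C)(C)O)C1=CC(=O)C2=C(C1=O)C(=O)C=CC2=O
F7 | step 10 | 2-[(1R,2E)-1-[(tert-butyldimethylsilyl)oxy]-4-hydroxy-4-methylpent-2-en-1-yl]-5,8-dihydroxynaphthalene-1,4-dione | CC(C)(C)[Si](C)(C)O[C@H](/C=C/C(C)(C)O)C1=CC(=O)c2c(O)ccc(O)c2C1=O
F8 | step 10 | 2-[(1R,2E)-1,4-dihydroxy-4-methylpent-2-en-1-yl]-5,8-dihydroxynaphthalene-1,4-dione | O[C@H](/C=C/C(C)(C)O)C1=CC(=O)c2c(O)ccc(O)c2C1=O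
F9 | step 3 | (3E)-2-methyl-7-(trimethylsilyl)hept-3-en-6-yne-2,5-diol, racemic | OC(/C=C/C(C)(C)O)C#C[Si](C)(C)C
F10 | step 3 | (4E)-6-hydroxy-6-methyl-1-(trimethylsilyl)hept-4-en-1-yn-3-one | O=C(/C=C/C(C)(C)O)C#C[Si](C)(C)C
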